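## The problem

The target is a pentacyclic amino bis-lactone in which a 3-methylbutenolide (ring A) is fused through its γ-carbon, an N,O-aminal carbon, and its β-carbon to an azepine (ring B) whose nitrogen is shared with a pyrrolidine (ring C). The ring B carbon next to the B/C ring-fusion carbon is the spiro centre of an α-methyl-γ-butyrolactone (ring D), and the other α-carbon of the pyrrolidine carries a second α-methyl-γ-butyrolactone (ring E). Seven stereocentres must be set: the aminal carbon (S), the spiro carbon (S), the ring D α-carbon (R), the ring-fusion carbon (S), the pyrrolidine carbon bearing ring E (S), and the γ- and α-carbons of ring E (both S). The ring-fusion carbon is the natural anchor, because it can direct the 2,5-trans pyrrolidine and, through it, the threo junction and the cis methyl of ring E. The spiro carbon is harder: its C–O bond lies on the face of ring B that carries the ring-fusion hydrogen and its ring D methylene on the face of the neighbouring pyrrolidine methylene, which is the opposite of what a carbon nucleophile adding to a ring B ketone from the open face would give, and the ring D methyl cannot be corrected with base without endangering the like centre of ring E. The aminal carbon is also the γ-position of ring A, so it ionises to an iminium carboxylate and its hydrogen is acidic, which rules out strong base, hard nucleophiles and hydrogenolysis once ring A is in place; a free secondary amine next to ring E can also suffer O-to-N acyl shift. The enabling feature is the CH2–CH2 unit of ring B, which links the spiro carbon, reachable at the ketone level, to the electron-poor β-carbon of ring A: this is the pattern of a ring-opened cyclopropanol adding as a β-keto alkyl radical to a butenolide. The spiro and ring-fusion carbons then map onto the carboxyl and α-carbons of L-pyroglutamic acid.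

## Retrosynthesis

**Ring D acyl C–O bond and the ring D methyl centre (23 from 21 through 22).** Ring D is opened to hydroxy ester 22, and its α-stereocentre is traced to hydrogenation of E-enoate 21. Reducing before ring closure puts the new centre under A(1,3) control of the tertiary carbinol. Kinetic hydrogen delivery to a preformed spiro α-methylene lactone would more likely push the methyl toward the pyrrolidine, and base equilibration is not tolerable here. The forward step must reduce a trisubstituted enoate on one face while leaving the tetrasubstituted butenolide and the aminal alone.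

**The C=C bond, the tertiary C–O bond and the exocyclic carbon (21 from 19, 18 and 17).** The enoate is cut by a Wittig disconnection to α-hydroxy aldehyde 20, which comes from diol 19, the dihydroxylation product of exocyclic alkene 18. Alkene 18 comes from ketone 17 by methylenation. The obvious neighbour, adding a three-carbon nucleophile straight to 17, is rejected. In azepanone 17 the pyrrolidine methylene on the ring-fusion carbon shields one face of the carbonyl, so a carbon nucleophile would enter from the face of the ring-fusion hydrogen and give the spiro epimer. Delivering oxygen last from that same open face gives the required configuration. The forward steps must be non-basic, because the ring-fusion hydrogen of 17 and the γ-hydrogen of ring A are both labile.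

**The ring B bond from CH2 to the butenolide β-carbon (17 from 16).** This is the strategic cut. Ketone 17 is the ring-closed, re-oxidised form of the β-keto radical released from cyclopropanol 16. It removes a seven-membered ring in one step and leaves a monocyclic pyrrolidine carrying three appendages. The forward reaction needs a 7-exo radical closure onto ring A that beats premature oxidation or reduction of the radical, and an oxidative termination that restores the butenolide.

**The N–C(aminal) bond (16 from 13 and 14).** The butenolide is attached to nitrogen by substitution of bromide 14 with the amine 15 released from carbamate 13. Forming the aminal first makes ring A the tethered radical acceptor. The forward step needs N-alkylation of a hindered amine without conjugate addition or acyl shift.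

**The cyclopropane C–C bonds (13 from 10, 9 and 7).** The cyclopropanol is traced to methyl ketone 10 through silyl enol ether 11 and Simmons–Smith methylene transfer. Ketone 10 comes from acid 7 through Weinreb amide 9. A Kulinkovich reaction on an ester would be one step, but it cannot distinguish an ester from lactone E. The acid-based sequence touches only the carboxyl group.

**The pyrrolidine–ring E bond and the ring E methyl centre (7 from 6, 5 and 2).** Ring E is disconnected at the bond to the pyrrolidine by a vinylogous Mannich reaction of silyloxyfuran 2 with the N-acyliminium ion from methoxy aminal 5, followed by hydrogenation of butenolide 6. The ester on the iminium ion is kept on purpose, because it is the group known to steer the furan to the trans face. Hydrogenation also frees the acid from its benzyl ester.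

**Starting materials (5 from 3; 2 and 14 from 1).** Methoxy aminal 5 comes from commercial N-Boc-L-pyroglutamic acid benzyl ester 3 by partial reduction. Both furanone reagents, 2 and 14, come from commercial 3-methylfuran-2(5H)-one 1.

## Roads not taken

Alternative 1: A C2-symmetric pyrrolidine from the chiral pool. The cut is at both N–C bonds of ring C. D-mannitol A1 is degraded, by removal of its two central hydroxyl groups and benzylation of the terminal ones, to the (2R,5R)-dimesylate A2. A benzylic primary amine then displaces both leaving groups with inversion and closes the trans-pyrrolidine A3, which is (2S,5S)-1-benzyl-2,5-bis(benzyloxymethyl)pyrrolidine.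
- Merit: the trans relationship of the pyrrolidine is fixed by the starting material and involves no facial selectivity. In this respect it is more secure than the iminium addition used here.
- Weakness: the two identical arms of A3 must be told apart and then built separately into ring E (two new stereocentres) and into the spiro carbon with rings B and A. This costs many protecting-group and oxidation-state changes, and the hard centres are still unsolved after the key step. In addition, once the central hydroxyls of A1 are gone the remaining carbinol centres carry the (2S,5S) descriptors, so reaching A2 needs an extra inversion of both centres.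
- Comparison: the chosen plan sets against it an addition that is directed by the ester and also delivers ring E with its junction stereocentre in the same step.

Alternative 2: Iodine-triggered amination–lactonisation. The cut is at the N–C bond of the ring-fusion carbon and the C–O bond of the spiro carbon. An electrophilic iodine source activates a Z-trisubstituted alkene, the N-benzylamine closes ring C, and the derived aziridinium ion is opened at the tertiary carbon by the carboxylate, giving the bis-lactone A4.
- Merit: the spiro centre, ring C and ring D form in one operation, oxygen is delivered with inversion at the tertiary carbon, and the ring D methyl comes from a preformed fragment. For the spiro centre this is better than the chosen plan, which needs four steps and two face-selective events after the key step.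
- Weakness: it needs a long acyclic precursor with defined alkene geometry and preset stereocentres, and rings B and A must still be closed from the masked arm of A4 after debenzylation.
- Comparison: the chosen plan sets against it a short precursor and the use of ring A itself as the ring-closing acceptor.

Alternative 3: Intramolecular Schmidt ring expansion. The cut is at both N–C bonds of the ring-fusion nitrogen. Under Lewis or Brønsted acid a secondary azide adds to a spiro-lactone cyclohexanone and the ring-fusion carbon migrates to nitrogen with loss of nitrogen, giving lactam A5.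
- Merit: rings B and C arise together with retention at the migrating carbon, and the spiro centre is set earlier on a carbocycle, where control is easier than on the azepanone used here.
- Weakness: A5 is a lactam at the carbon that must become the aminal carbon. All of ring A must be grafted onto a hindered lactam late, and the azide precursor already needs four stereocentres.
- Comparison: the chosen plan sets against it the early installation of ring A and a ring closure that forms a C–C bond rather than relying on late lactam elaboration.

Key step: step 10

Assumption: the aminal carbon equilibrates through the ring-opened iminium carboxylate. Bromide 14 is therefore used as the racemate, and the (S) configuration drawn for 16, 17 and 23 is taken to be the one favoured at equilibrium in the fused system.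

## Steps

Step 1
Reactants: 1 3-methylfuran-2(5H)-one
Product: 2 3-methyl-2-(triisopropylsilyloxy)furan
Conditions: TIPSOTf, Et3N, CH2Cl2, 0 °C
Reagents that add atoms: triisopropylsilyl trifluoromethanesulfonate, CC(C)[Si](C(C)C)(C(C)C)OS(=O)(=O)C(F)(F)F
Why: Soft enolisation of the butenolide at the γ-position and O-silylation give the aromatic 2-silyloxyfuran, the standard nucleophile for vinylogous Mannich reactions.

Step 2
Reactants: 3 N-Boc-L-pyroglutamic acid benzyl ester
Product: 5 2-benzyl 1-tert-butyl (2S)-5-methoxypyrrolidine-1,2-dicarboxylate, via hemiaminal 4 (not isolated)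
Conditions: LiBHEt3, THF, −78 °C; H2O quench; then MeOH, PPTS, rt
Reagents that add atoms: methanol, CO
Why: The Boc-activated lactam carbonyl is reduced in preference to the benzyl ester, and acid-catalysed methanolysis of the hemiaminal gives the N,O-acetal; the mixture at the new acetal carbon does not matter because it becomes planar in step 3.

Step 3
Reactants: 5 2-benzyl 1-tert-butyl (2S)-5-methoxypyrrolidine-1,2-dicarboxylate; 2 3-methyl-2-(triisopropylsilyloxy)furan
Product: 6 2-benzyl 1-tert-butyl (2S,5S)-5-[(2S)-4-methyl-5-oxo-2,5-dihydrofuran-2-yl]pyrrolidine-1,2-dicarboxylate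
Conditions: TIPSOTf (10 mol%), CH2Cl2, −78 to 0 °C
Reagents that add atoms: none
Why: Vinylogous Mannich reaction: the silyl triflate ionises the N,O-acetal to the N-acyliminium ion and the furan attacks through its 5-position on the face anti to the ester, giving the 2,5-trans pyrrolidine. The threo junction (S at the new butenolide carbon) is the usual outcome for silyloxyfurans with cyclic N-acyliminium ions.

Step 4
Reactants: 6 2-benzyl 1-tert-butyl (2S,5S)-5-[(2S)-4-methyl-5-oxo-2,5-dihydrofuran-2-yl]pyrrolidine-1,2-dicarboxylate
Product: 7 (2S,5S)-1-(tert-butoxycarbonyl)-5-[(2S,4S)-4-methyl-5-oxooxolan-2-yl]pyrrolidine-2-carboxylic acid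
Conditions: H2 (1 atm), 10% Pd/C, EtOAc, rt
Reagents that add atoms: none
Why: Heterogeneous hydrogenation adds hydrogen to the butenolide face opposite the pyrrolidine substituent, which places the methyl cis to it (S), and the same conditions cleave the benzyl ester by hydrogenolysis.

Step 5
Reactants: 7 (2S,5S)-1-(tert-butoxycarbonyl)-5-[(2S,4S)-4-methyl-5-oxooxolan-2-yl]pyrrolidine-2-carboxylic acid
Product: 9 tert-butyl (2S,5S)-2-[methoxy(methyl)carbamoyl]-5-[(2S,4S)-4-methyl-5-oxooxolan-2-yl]pyrrolidine-1-carboxylate, via acyl imidazole 8 (not isolated)
Conditions: CDI, CH2Cl2, rt; then MeNHOMe·HCl, rt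
Reagents that add atoms: N,O-dimethylhydroxylamine hydrochloride, CNOC.Cl
Why: Weinreb amide formation through the acyl imidazole activates only the free acid; the carbamate-protected α-centre cannot form an oxazolone and should keep its configuration.

Step 6
Reactants: 9 tert-butyl (2S,5S)-2-[methoxy(methyl)carbamoyl]-5-[(2S,4S)-4-methyl-5-oxooxolan-2-yl]pyrrolidine-1-carboxylate
Product: 10 tert-butyl (2S,5S)-2-acetyl-5-[(2S,4S)-4-methyl-5-oxooxolan-2-yl]pyrrolidine-1-carboxylate
Conditions: MeMgBr, THF, −40 to −10 °C; aq. NH4Cl quench
Reagents that add atoms: methylmagnesium bromide, C[Mg]Br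
Why: Weinreb ketone synthesis: the chelated tetrahedral intermediate stops at the ketone stage, and at low temperature the amide should react ahead of the α-branched lactone.

Step 7
Reactants: 10 tert-butyl (2S,5S)-2-acetyl-5-[(2S,4S)-4-methyl-5-oxooxolan-2-yl]pyrrolidine-1-carboxylate
Product: 13 tert-butyl (2S,5S)-2-(1-hydroxycyclopropyl)-5-[(2S,4S)-4-methyl-5-oxooxolan-2-yl]pyrrolidine-1-carboxylate, via silyl enol ether 11 (not isolated), via silyloxycyclopropane 12 (not isolated)
Conditions: LiN(SiMe3)2, TMSCl, THF, −78 °C; solvent exchange; Et2Zn, CH2I2, CH2Cl2, 0 °C to rt; then citric acid, MeOH, rt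
Reagents that add atoms: diiodomethane, ICI
Why: Kinetic enolisation with in situ silylation takes the methyl side of the ketone, which is far more acidic than the lactone; Simmons–Smith cyclopropanation (Furukawa variant) of the electron-rich enol ether then builds the ring, and mild methanolysis frees the cyclopropanol. No stereocentre is created.

Step 8
Reactants: 1 3-methylfuran-2(5H)-one
Product: 14 5-bromo-3-methylfuran-2(5H)-one (racemic)
Conditions: NBS, AIBN (cat.), PhCF3, 80 °C
Reagents that add atoms: N-bromosuccinimide, O=C1CCC(=O)N1Br
Why: Wohl–Ziegler bromination at the γ-position, where the radical is stabilised by the ring oxygen and the conjugated system; this is the established way to make this butenolide-transfer reagent.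

Step 9
Reactants: 13 tert-butyl (2S,5S)-2-(1-hydroxycyclopropyl)-5-[(2S,4S)-4-methyl-5-oxooxolan-2-yl]pyrrolidine-1-carboxylate; 14 5-bromo-3-methylfuran-2(5H)-one
Product: 16 (3S,5S)-5-{(2S,5S)-5-(1-hydroxycyclopropyl)-1-[(2S)-4-methyl-5-oxo-2,5-dihydrofuran-2-yl]pyrrolidin-2-yl}-3-methyloxolan-2-one, via amino cyclopropanol 15 (not isolated)
Conditions: TFA, CH2Cl2, 0 °C; concentrate; then 14, iPr2NEt, MeCN, −20 °C to rt
Reagents that add atoms: none
Why: Acidolysis removes the Boc group, and the amine is freed only in the presence of the bromide, which limits O-to-N acyl shift from ring E; substitution at the acyloxy-stabilised carbon (SN1-like N-alkylation) favours nitrogen over the tertiary hydroxyl. The aminal epimers interconvert through the iminium carboxylate and are carried on together.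

Step 10
Reactants: 16 (3S,5S)-5-{(2S,5S)-5-(1-hydroxycyclopropyl)-1-[(2S)-4-methyl-5-oxo-2,5-dihydrofuran-2-yl]pyrrolidin-2-yl}-3-methyloxolan-2-one
Product: 17 tricyclic keto butenolide with rings A to C closed
Conditions: Mn(acac)3 (2.2 equiv), Cu(OAc)2 (0.2 equiv), degassed MeCN–AcOH (9:1), 60 °C, high dilution
Reagents that add atoms: none
Why: Ligand exchange gives a cyclopropoxide of trivalent manganese; one-electron oxidation and β-scission open the ring to the ketone and a primary β-keto alkyl radical. This nucleophilic radical adds to the electron-poor β-carbon of ring A and closes the azepine (ring B) in the 7-exo-trig mode, with the methyl-bearing alkene carbon left outside the new ring. The tertiary α-lactone radical is intercepted by divalent copper and loses the hydrogen on the former β-carbon, restoring the conjugated tetrasubstituted butenolide; the monovalent copper is reoxidised by the second equivalent of Mn(acac)3. The closest known reaction type is the oxidative free-radical cyclisation of cyclopropanols and β-dicarbonyl compounds onto electron-poor alkenes with manganese and copper oxidants, usually to five- and six-membered rings; the seven-membered closure is an extension that the short nitrogen-containing tether and the polarity match should allow. No stereocentre is created: the β-carbon returns to sp2, the ring-fusion carbon is not involved and the aminal carbon equilibrates. The step needs cyclisation to outrun copper oxidation of the primary radical and hydrogen abstraction; substoichiometric Cu(OAc)2, dilution and the activated acceptor secure this, and 8-endo attack at the α-carbon is disfavoured by polarity and by the methyl group.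

Step 11
Reactants: 17 tricyclic keto butenolide
Product: 18 exocyclic methylene compound (C=CH2 in place of the ring B ketone)
Conditions: Zn, CH2Br2, TiCl4, THF–CH2Cl2, 0 °C to rt
Reagents that add atoms: dibromomethane, BrCBr
Why: Takai–Lombardo methylenation: the non-basic zinc–titanium gem-dimetallic reagent converts the ketone without enolising the ring-fusion carbon or touching the lactones, and it removes the only source of epimerisation at that carbon.

Step 12
Reactants: 18 exocyclic methylene compound
Product: 19 diol (tertiary hydroxyl on the future spiro carbon and CH2OH)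
Conditions: OsO4 (2 mol%), NMO, acetone–H2O, rt
Reagents that add atoms: 4-methylmorpholine N-oxide, C[N+]1([O-])CCOCC1; water, O
Why: Catalytic osmium tetroxide dihydroxylation: the pyrrolidine methylene on the ring-fusion carbon shields one face of the exocyclic alkene, so osmium should add to the face that carries the ring-fusion hydrogen. That places the tertiary oxygen cis to this hydrogen, as ring D requires, and is the opposite of what carbon addition to ketone 17 from the same open face would give. The tetrasubstituted, electron-poor butenolide does not react.

Step 13
Reactants: 19 diol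
Product: 21 E-enoate (19 with CH2OH replaced by (E)-CH=C(CH3)CO2Et), via hydroxy aldehyde 20 (not isolated)
Conditions: TEMPO (cat.), PhI(OAc)2, CH2Cl2, rt; then Ph3P=C(CH3)CO2Et, 40 °C
Reagents that add atoms: ethyl 2-(triphenylphosphoranylidene)propanoate, CCOC(=O)C(C)=P(c1ccccc1)(c1ccccc1)c1ccccc1
Why: Oxoammonium oxidation takes only the primary alcohol, giving an α-hydroxy aldehyde with no α-hydrogen; the stabilised Wittig ylide then reacts without added base to give the E-enoate, whose geometry keeps the ester away from the hydroxyl until the alkene is reduced.

Step 14
Reactants: 21 E-enoate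
Product: 23 CNP0155196.1, via hydroxy ester 22 (not isolated)
Conditions: H2 (4 bar), 5% Rh/Al2O3, EtOAc, rt; then PPTS (cat.), PhMe, 60 °C
Reagents that add atoms: none
Why: In the rotamer that puts the small hydroxyl in the alkene plane (A(1,3) strain with the cis methyl), the enoate face opposite the ring-fusion carbon is open; hydrogen delivery there gives the (R) centre of ring D. Acid-catalysed lactonisation of the tertiary γ-hydroxy ester then closes ring D; no base is used, so the ring E methyl and the aminal are not disturbed.

## Compound list

1 | 3-methylfuran-2(5H)-one | CC1=CCOC1=O | starting material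
2 | 3-methyl-2-(triisopropylsilyloxy)furan | Cc1ccoc1O[Si](C(C)C)(C(C)C)C(C)C | intermediate
3 | 2-benzyl 1-tert-butyl (2S)-5-oxopyrrolidine-1,2-dicarboxylate (N-Boc-L-pyroglutamic acid benzyl ester) | O=C(OCc1ccccc1)[C@@H]1CCC(=O)N1C(=O)OC(C)(C)C | starting material
4 | 2-benzyl 1-tert-butyl (2S)-5-hydroxypyrrolidine-1,2-dicarboxylate (both C5 epimers) | O=C(OCc1ccccc1)[C@@H]1CCC(O)N1C(=O)OC(C)(C)C | intermediate
5 | 2-benzyl 1-tert-butyl (2S)-5-methoxypyrrolidine-1,2-dicarboxylate (both C5 epimers) | O=C(OCc1ccccc1)[C@@H]1CCC(OC)N1C(=O)OC(C)(C)C | intermediate
6 | 2-benzyl 1-tert-butyl (2S,5S)-5-[(2S)-4-methyl-5-oxo-2,5-dihydrofuran-2-yl]pyrrolidine-1,2-dicarboxylate | O=C(OCc1ccccc1)[C@@H]1CC[C@@H]([C@@H]2C=C(C)C(=O)O2)N1C(=O)OC(C)(C)C | intermediate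
7 | (2S,5S)-1-(tert-butoxycarbonyl)-5-[(2S,4S)-4-methyl-5-oxooxolan-2-yl]pyrrolidine-2-carboxylic acid | OC(=O)[C@@H]1CC[C@@H]([C@@H]2C[C@H](C)C(=O)O2)N1C(=O)OC(C)(C)C | intermediate
8 | tert-butyl (2S,5S)-2-(1H-imidazol-1-ylcarbonyl)-5-[(2S,4S)-4-methyl-5-oxooxolan-2-yl]pyrrolidine-1-carboxylate | O=C(n1ccnc1)[C@@H]1CC[C@@H]([C@@H]2C[C@H](C)C(=O)O2)N1C(=O)OC(C)(C)C | intermediate
9 | tert-butyl (2S,5S)-2-[methoxy(methyl)carbamoyl]-5-[(2S,4S)-4-methyl-5-oxooxolan-2-yl]pyrrolidine-1-carboxylate | CON(C)C(=O)[C@@H]1CC[C@@H]([C@@H]2C[C@H](C)C(=O)O2)N1C(=O)OC(C)(C)C | intermediate
10 | tert-butyl (2S,5S)-2-acetyl-5-[(2S,4S)-4-methyl-5-oxooxolan-2-yl]pyrrolidine-1-carboxylate | CC(=O)[C@@H]1CC[C@@H]([C@@H]2C[C@H](C)C(=O)O2)N1C(=O)OC(C)(C)C | intermediate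
11 | tert-butyl (2S,5S)-2-[1-(trimethylsilyloxy)ethenyl]-5-[(2S,4S)-4-methyl-5-oxooxolan-2-yl]pyrrolidine-1-carboxylate | C=C(O[Si](C)(C)C)[C@@H]1CC[C@@H]([C@@H]2C[C@H](C)C(=O)O2)N1C(=O)OC(C)(C)C | intermediate
12 | tert-butyl (2S,5S)-2-[1-(trimethylsilyloxy)cyclopropyl]-5-[(2S,4S)-4-methyl-5-oxooxolan-2-yl]pyrrolidine-1-carboxylate | C[Si](C)(C)OC1(CC1)[C@@H]1CC[C@@H]([C@@H]2C[C@H](C)C(=O)O2)N1C(=O)OC(C)(C)C | intermediate
13 | tert-butyl (2S,5S)-2-(1-hydroxycyclopropyl)-5-[(2S,4S)-4-methyl-5-oxooxolan-2-yl]pyrrolidine-1-carboxylate | OC1(CC1)[C@@H]1CC[C@@H]([C@@H]2C[C@H](C)C(=O)O2)N1C(=O)OC(C)(C)C | intermediate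
14 | 5-bromo-3-methylfuran-2(5H)-one (racemic) | CC1=CC(Br)OC1=O | intermediate
15 | (3S,5S)-5-[(2S,5S)-5-(1-hydroxycyclopropyl)pyrrolidin-2-yl]-3-methyloxolan-2-one | OC1(CC1)[C@@H]1CC[C@@H]([C@@H]2C[C@H](C)C(=O)O2)N1 | intermediate
16 | (3S,5S)-5-{(2S,5S)-5-(1-hydroxycyclopropyl)-1-[(2S)-4-methyl-5-oxo-2,5-dihydrofuran-2-yl]pyrrolidin-2-yl}-3-methyloxolan-2-one (drawn as the S aminal epimer; both epimers are carried on) | OC1(CC1)[C@@H]1CC[C@@H]([C@@H]2C[C@H](C)C(=O)O2)N1[C@H]1OC(=O)C(C)=C1 | intermediate
17 | tricyclic keto butenolide: the aminal carbon (S) of 3-methylbutenolide ring A is bonded to N and its β-carbon carries CH2CH2C(=O), which closes azepanone ring B onto the ring-fusion carbon (S) of pyrrolidine ring C; the other pyrrolidine α-carbon (S) bears the (2S,4S)-4-methyl-5-oxooxolan-2-yl group | CC1=C2CCC(=O)[C@@H]3CC[C@@H]([C@@H]4C[C@H](C)C(=O)O4)N3[C@H]2OC1=O | intermediate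
18 | as 17, with the ring B ketone replaced by an exocyclic C=CH2 | CC1=C2CCC(=C)[C@@H]3CC[C@@H]([C@@H]4C[C@H](C)C(=O)O4)N3[C@H]2OC1=O | intermediate
19 | as 17, with the ring B ketone carbon replaced by a carbon bearing OH and CH2OH (R at this carbon; OH cis to the ring-fusion hydrogen) | CC1=C2CC[C@](O)(CO)[C@@H]3CC[C@@H]([C@@H]4C[C@H](C)C(=O)O4)N3[C@H]2OC1=O | intermediate
20 | as 19, with CH2OH oxidised to CHO (R at the carbinol carbon) | CC1=C2CC[C@](O)(C=O)[C@@H]3CC[C@@H]([C@@H]4C[C@H](C)C(=O)O4)N3[C@H]2OC1=O | intermediate
21 | as 19, with CH2OH replaced by (E)-CH=C(CH3)CO2Et (S at the carbinol carbon) | CC1=C2CC[C@](O)(/C=C(\C)C(=O)OCC)[C@@H]3CC[C@@H]([C@@H]4C[C@H](C)C(=O)O4)N3[C@H]2OC1=O | intermediate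
22 | as 21, with the alkene reduced to CH2–CH(CH3)CO2Et (S at the carbinol carbon, R at the new methyl-bearing carbon) | CC1=C2CC[C@](O)(C[C@@H](C)C(=O)OCC)[C@@H]3CC[C@@H]([C@@H]4C[C@H](C)C(=O)O4)N3[C@H]2OC1=O | intermediate
23 | CNP0155196.1: pentacyclic butenolide aminal bis-lactone; aminal carbon S, spiro carbon S, ring D α-carbon R, ring-fusion carbon S, pyrrolidine carbon bearing ring E S, ring E (2S,4S) | CC1=C2CC[C@]3(C[C@@H](C)C(=O)O3)[C@@H]3CC[C@@H]([C@@H]4C[C@H](C)C(=O)O4)N3[C@H]2OC1=O | target

## Step count and least certain steps

Total step count: 14. Longest linear sequence: 12 steps (steps 2–7 and 9–14, from 3); steps 1 and 8 are side branches from 1.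

**Step 10 (key step).**
- Risk: oxidation of the primary β-keto radical by copper, or its reduction, before the slow seven-membered closure. The final elimination may take a methyl hydrogen instead of the ring hydrogen and so fail to restore the conjugated butenolide directly. Epimerisation at the ring-fusion carbon of the α-amino ketone and oxidation of the tertiary amine by the manganese reagent are further possibilities.
- Fallback: this sets out from 13 and returns at 17, forming the same C–C bond by two-electron chemistry and closing ring B by aminal formation. Mucobromic acid is converted with methanol and catalytic H2SO4 into 3,4-dibromo-5-methoxyfuran-2(5H)-one F1. Palladium-catalysed ring-opening cross-coupling of cyclopropanol 13 with F1 (Pd(OAc)2, XPhos, Cs2CO3, toluene) at the more reactive β-bromide gives the bromobutenolide keto carbamate F2. Stille methylation of the remaining α-bromide (Me4Sn, Pd(PPh3)4, zerovalent palladium) gives the methylbutenolide keto carbamate F3. TFA then removes the Boc group, and warming with PPTS in toluene lets the amine displace methanol at the acetal carbon to give 17.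

**Step 12.**
- Risk: poor or reversed facial selectivity in the osmylation, if the azepine adopts a conformation in which the face of the ring-fusion hydrogen is the more hindered one. Slow turnover through amine coordination to osmium is also possible.
- Fallback: this sets out from 17 and returns at 23. Carbon and oxygen delivery are stereocomplementary, so if the open face proves to be the other one, carbon addition gives the right spiro epimer. A zinc-mediated Barbier addition of ethyl 2-(bromomethyl)acrylate (Zn, THF) to the ketone gives the hydroxy α-methylene ester F4, which lactonises on acidic work-up to the α-methylene spirolactone F5. Hydrogenation of its exocyclic alkene over Rh/Al2O3 then gives 23. The facial selectivity of this hydrogenation is not assured.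

**Step 14.**
- Risk: insufficient facial selectivity in the enoate reduction, or hydrogenolysis at the allylic aminal C–O bond.
- Fallback: this sets the methyl centre under thermodynamic rather than kinetic control, setting out from 19 and returning at 23. Oxidation to 20 as in step 13, followed by Wittig reaction with 2-(triphenylphosphoranylidene)propanal, gives the E-enal F6. Hydrogenation of the alkene gives the spiro lactol F7, whose methyl centre equilibrates through the open-chain aldehyde under mild amine catalysis that leaves lactones untouched. Oxidation with Ag2CO3 on Celite (Fétizon conditions) then gives 23.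

**Step 9.**
- Risk: slow alkylation of the hindered amine, competing conjugate addition to the bromobutenolide, or O-to-N acyl shift from ring E once the amine is free.
- Fallback: this replaces substitution by dehydrative condensation, setting out from 15 (made from 13 as in step 9) and 14 and returning at 16. Hydrolysis of 14 in aqueous acetone with NaHCO3 gives 5-hydroxy-3-methylfuran-2(5H)-one F8. Its open aldehyde form condenses with the trifluoroacetate salt of 15 (molecular sieves, toluene, 50 °C), and the iminium carboxylate closes to 16.

**Step 6.**
- Risk: competing Grignard addition to lactone E.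
- Fallback: this sets out from 7 and returns at 10. Coupling of 7 with ethanethiol (EDC, DMAP) gives the S-ethyl thioester F9. Fukuyama coupling with MeZnI and PdCl2(PPh3)2 in THF gives 10 under conditions that do not touch lactones.

## Further compounds

F1 | step 10 | 3,4-dibromo-5-methoxyfuran-2(5H)-one | COC1OC(=O)C(Br)=C1Br
F2 | step 10 | tert-butyl (2S,5S)-2-[3-(4-bromo-2-methoxy-5-oxo-2,5-dihydrofuran-3-yl)propanoyl]-5-[(2S,4S)-4-methyl-5-oxooxolan-2-yl]pyrrolidine-1-carboxylate | COC1OC(=O)C(Br)=C1CCC(=O)[C@@H]1CC[C@@H]([C@@H]2C[C@H](C)C(=O)O2)N1C(=O)OC(C)(C)C
F3 | step 10 | tert-butyl (2S,5S)-2-[3-(2-methoxy-4-methyl-5-oxo-2,5-dihydrofuran-3-yl)propanoyl]-5-[(2S,4S)-4-methyl-5-oxooxolan-2-yl]pyrrolidine-1-carboxylate | COC1OC(=O)C(C)=C1CCC(=O)[C@@H]1CC[C@@H]([C@@H]2C[C@H](C)C(=O)O2)N1C(=O)OC(C)(C)C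
F4 | step 12 | hydroxy α-methylene ester (17 with the ketone carbon bearing OH and CH2C(=CH2)CO2Et; S at the carbinol carbon) | CC1=C2CC[C@](O)(CC(=C)C(=O)OCC)[C@@H]3CC[C@@H]([C@@H]4C[C@H](C)C(=O)O4)N3[C@H]2OC1=O
F5 | step 12 | α-methylene spirolactone (23 with C=CH2 in place of the ring D CH–CH3) | CC1=C2CC[C@]3(CC(=C)C(=O)O3)[C@@H]3CC[C@@H]([C@@H]4C[C@H](C)C(=O)O4)N3[C@H]2OC1=O
F6 | step 14 | E-enal (21 with CHO in place of CO2Et) | CC1=C2CC[C@](O)(/C=C(\C)C=O)[C@@H]3CC[C@@H]([C@@H]4C[C@H](C)C(=O)O4)N3[C@H]2OC1=O
F7 | step 14 | spiro lactol (23 with the ring D C=O reduced to CH–OH) | CC1=C2CC[C@]3(C[C@@H](C)C(O)O3)[C@@H]3CC[C@@H]([C@@H]4C[C@H](C)C(=O)O4)N3[C@H]2OC1=O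
F8 | step 9 | 5-hydroxy-3-methylfuran-2(5H)-one | CC1=CC(O)OC1=O
F9 | step 6 | tert-butyl (2S,5S)-2-[(ethylsulfanyl)carbonyl]-5-[(2S,4S)-4-methyl-5-oxooxolan-2-yl]pyrrolidine-1-carboxylate | CCSC(=O)[C@@H]1CC[C@@H]([C@@H]2C[C@H](C)C(=O)O2)N1C(=O)OC(C)(C)C
A1 | alternative 1 | D-mannitol | OC[C@@H](O)[C@@H](O)[C@H](O)[C@H](O)CO
A2 | alternative 1 | (2R,5R)-1,6-bis(benzyloxy)hexane-2,5-diyl dimethanesulfonate | CS(=O)(=O)O[C@@H](COCc1ccccc1)CC[C@H](COCc1ccccc1)OS(C)(=O)=O
A3 | alternative 1 | (2S,5S)-1-benzyl-2,5-bis(benzyloxymethyl)pyrrolidine | c1ccccc1COC[C@@H]1CC[C@@H](COCc2ccccc2)N1Cc1ccccc1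
A4 | alternative 2 | N-benzyl trans-pyrrolidine bis-lactone with masked butenolide arm | CCOC(OCC)/C(CC[C@]1(C[C@@H](C)C(=O)O1)[C@@H]1CC[C@@H]([C@@H]2C[C@H](C)C(=O)O2)N1Cc1ccccc1)=C(/C)C(=O)OC(C)(C)C
A5 | alternative 3 | tetracyclic lactam bis-lactone | O=C1CCC[C@]2(C[C@@H](C)C(=O)O2)[C@@H]2CC[C@@H]([C@@H]3C[C@H](C)C(=O)O3)N12
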